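## The problem

Target **38** is a ten-membered carbocycle fused to an α-(hydroxymethyl)butenolide. The ring atoms are numbered C1 (AcO–CH beside the Z olefin), C2 (CH2), C3 (butenolide β-carbon), C6 (lactone O–CH), C7=C8(CH3) (E), C9 (AcO–CH), C10 (CH2) and C11=C12(CH3) (Z, C12 bonded to C1); C4 (bearing CH2OH) and C5 (C=O) complete the lactone. A synthesis has to close a strained ten-membered ring containing one E and one Z trisubstituted olefin; end-to-end closure would fight transannular strain and would need both geometries fixed in an open chain. There are only three stereocentres, C1 (S), C6 (R) and C9 (S), but they are separated by sp2 carbons: C9 can speak to C6 only through the olefin carbon C8, and C1 has no neighbour to direct it, so it needs reagent control on the finished ring. The functional groups are delicate: two allylic acetates, a butenolide whose C6 hydrogen is both allylic and γ-acidic, a 1,5-diene that cyclises across the ring under acid, and a primary allylic alcohol that must stay free beside two acylated secondary ones. The enabling feature is that C1(O)–C2–C3–C6–C7=C8 is the retron of an oxy-Cope rearrangement, and that rejoining C1 to C8 folds the Z olefin C11=C12 with C10 and C9 into a cyclohexene, ring A. The ten-membered ring can therefore arise by four-carbon expansion of ring A, with the Z olefin locked in the small ring, the E olefin and C6 written by a chair transition state, and C4–C5 carried in on one migrating arm. The price is a ring A with a quaternary C8 flanked by two oxygenated carbons whose oxygens are anti while the two alkenyl arms are trans; that relationship is the real stereochemical problem of the route.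

## Retrosynthesis

**38 ⇒ 37 ⇒ 35 ⇒ 34 (O–acyl and O–silyl bonds only).** The acetates cannot be carried through enolate chemistry, so they are placed last. The free primary alcohol of **38** is masked in **37** as a silyl ether. **37** comes from triol **35** by silylation of the unhindered primary hydroxyl and acetylation of the two secondary ones in one flask. **35** is the desilylation product of butenolide **34**, which carries C1 OTBS and C9 OTIPS. The forward steps are asked only to tell a primary from two secondary hydroxyls and to avoid acid, which the 1,5-diene does not tolerate.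

**34 ⇒ 31 ⇒ 30 (C4–CH2OH bond and C3=C4 unsaturation).** C3 must be sp3 during ring formation, so the butenolide double bond is introduced afterwards by selenoxide elimination. The hydroxymethyl carbon is cut off as formaldehyde (aldol of the lactone enolate of **30**). The order matters: with CH2OH installed first (**31**), selenium enters anti to C2, hence syn to H-3, and the dianion cannot lose its β-oxygen. Precursor **30** is a plain trans-fused γ-lactone.

**30 ⇒ 28 ⇒ 27 ⇒ 26 ⇒ 25 (lactone O6–C5 acyl bond; C1 carbinol).** The lactone is opened to the 1,4-diol **28**, to be closed by oxoammonium oxidation. The diol is unmasked from the bis-PMB ether **27** in one DDQ step. The C1 carbinol of **26** is traced to ketone **25**. This is the one stereocentre that nothing in the ring can relay, so an oxazaborolidine reduction of the enone is used, and it is done before any enolate chemistry because a ketone would not survive that.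

**25 ⇒ 22 (key disconnection: cut C3–C6, rejoin C1–C8).** Every other single cut of the ten-membered ring gives an open chain that must be cyclised. This one gives a cyclohexenol, **22**, in which the Z olefin is a ring olefin and the E olefin does not yet exist. **22** has three stereocentres on a six-membered ring and two E alkenyl arms made from alkenyl iodides. The forward reaction must go through a single chair, which requires the arms to be trans and both E.

**22 ⇒ 21 ⇒ 20 ⇒ 19 ⇒ 18 (no C–C bond; C9 configuration).** **22** needs O9 anti to O1 and cis to the C8 methyl. Both reactions that build ring A prefer the opposite: hydride reduction of the dione places O9 cis to the larger allyl group, and a nucleophile at C1 avoids the face carrying the C8 arm and O9. Rather than force either, the route accepts the syn compound **18**, in which that same preference guarantees the trans arrangement of the arms. It then corrects C9 by desilylation (**19**), oxidation (**20**) and reduction (**21**). In **20** the axial C8 methyl and the C1 hydroxyl both send hydride to the face that gives the anti diol. The cost is three steps and a silyl exchange; the gain is that every stereochemical event follows the substrate's own bias.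

**18 ⇒ 11 + 16 (C1–C2 bond).** The tertiary carbinol is cut to enone **11** and the E alkenyllithium from iodide **16**. This is the convergent point. The forward addition must be 1,2 and must come from the C8-methyl face.

**11 ⇒ 10 ⇒ 9 ⇒ 8 ⇒ 7 (enol ether O–C6 bond, C6=C7, one-carbon degradation of allyl).** The geometry of the enol ether decides C6 in the key step, so an alkoxymethylene Wittig reaction (E/Z mixtures) is avoided. The O–C6 bond is made by copper-catalysed coupling of PMB alcohol with the E alkenyl iodide **10** (retention). **10** comes from aldehyde **9** by Takai olefination, and **9** from the allyl group of **7** by isomerisation to propenyl (**8**) and ozonolysis.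

**7 ⇒ 6 ⇒ 5 ⇒ 4 ⇒ 3 ⇒ 1 + 2 (C12–CH3, C11=C12, C8–allyl).** Enone **7** is reduced to ketone **6**, whose C12 methyl is cut off (MeI) to give **5**, the silyl ether of ketol **4**. **4** arises by desymmetrising reduction of the achiral dione **3**, made from **1** and **2**. This step fixes the quaternary C8; its C9 carbinol serves as a steering group and is later re-set.

**16 ⇒ 14 ⇒ 12 + 13.** The side arm comes from but-3-yn-1-ol by PMB protection and hydrozirconation–iodination.

## Roads not taken

Alternative 1: Nickel reductive ynal macrocyclisation, cutting C8–C9. The open-chain ynal **A1** (C9 aldehyde, C7≡C8–CH3 alkyne, Z-C11=C12 and the C3=C4 enoate already in place) would be closed with Ni(cod)2, IMes and Et3SiH. Zerovalent nickel couples aldehyde and alkyne oxidatively, the silane cleaves the nickel–oxygen bond and reductive elimination delivers hydrogen to C7, giving **A2**.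
- Merits: one step makes the ring, the E olefin (syn addition across the alkyne) and the C9 carbinol, already silylated and distinct from O1 and O6. The butenolide carbons are present as an enoate, so no selenium chemistry is needed. The route would probably be several steps shorter than the 26 used here.
- Weak points: **A1** is an open chain, so Z-C11=C12 and the tetrasubstituted enoate geometry must both be made without a ring to enforce them. Whether the aldehyde bonds to C8 (ten-membered ring, endocyclic E olefin) or to C7 (nine-membered ring, exocyclic olefin) rests on the ligand alone. The new C9 centre is controlled only by the folding of a forming medium ring. The closure is end-to-end and needs dilution.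
- Comparison: this road is better in step count and in differentiating the oxygens. The chosen plan sets against it that both olefin geometries and the C6/C9 relationship are fixed by rings and by a single chair, and that the ring is made without dilution.

Alternative 2: Grob fragmentation of a trans-decalin. Retrosynthetically C1–C8 is rejoined, as in the chosen plan, but C3–C6 is kept and a leaving group is placed on C7. KOtBu would ionise the C1 hydroxyl of mesylate **A3**, and the C1–C8 bond would break anti to the equatorial C7–OMs bond, giving **A4**.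
- Merits: the fragmentation is stereospecific and well understood, it needs no dilution, and decalin stereochemistry is predictable. C3 arrives as a masked ketone, so the butenolide could be built by an intramolecular olefination without selenium, and there is no enol ether geometry to control.
- Weak points: **A3** needs five stereocentres on the bicycle, one of which (C7) is sacrificed, and C6 has to be installed independently rather than relayed. A mesylate next to a quaternary carbon and a β-alkoxy group invites elimination. After fragmentation, C1 and C3 form a masked 1,3-dicarbonyl, and C4–C5 still have to be attached to it.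
- Comparison: this road is at least as good for the ring-forming step itself. The chosen plan sets against it that the Cope shift builds the C3–C6 bond, transfers C8 chirality to C6 and brings C4–C5 along in the same event, from a monocycle with three stereocentres.

Alternative 3: Carbonylative Stille macrocyclisation, cutting C12–C1 and C1–C2 with C1 supplied by CO. Pd2(dba)3 and AsPh3 under CO would join the Z alkenyl iodide and the allylic stannane of **A5** through an inserted carbonyl to give **A6**.
- Merits: this is the most convergent road and probably has the shortest linear sequence. The butenolide is complete before ring closure, so there is no late enolate chemistry, and C6 and C9 come from small acyclic building blocks.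
- Weak points: the ring is again closed end-to-end under dilution, and direct coupling without CO and coupling at the γ-terminus of the allyl stannane compete with the desired path. In **A6** the C2 methylene lies between a ketone and the butenolide; it is a vinylogous 1,3-dicarbonyl that invites enolisation, migration of the butenolide double bond and loss of the C6 configuration. The Z alkenyl iodide has to be made acyclically, and C1 still needs a reagent-controlled reduction.
- Comparison: this road wins on convergence and length. The chosen plan sets against it a ring formation that is unimolecular, needs no dilution and cannot give the wrong olefin geometry, and a C3 that stays sp3 until C1 has been reduced and protected.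

Key step: step 17

Remarks: atom locants C1–C12 are those defined under "The problem" and are kept for all intermediates. Alkali-metal salts that are only the conjugate base of a numbered compound are not numbered, except **23** and **24** of the key step. The oxazaborolidine reductions are assigned by the usual model, with the quaternary C8 as the large group in step 2 and the C12 alkenyl carbon as the large group in step 18.

Step 1
Reactants: 1 2-methylcyclohexane-1,3-dione; 2 allyl bromide
Product: 3 2-methyl-2-(prop-2-en-1-yl)cyclohexane-1,3-dione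
Conditions: aq NaOH (1 M), rt
Reagents that add atoms: none
Why: C-alkylation of the sodium enolate of a cyclic 1,3-dione with a soft allylic halide creates the quaternary C8; the product is achiral.

Step 2
Reactants: 3 2-methyl-2-(prop-2-en-1-yl)cyclohexane-1,3-dione
Product: 4 (2R,3R)-3-hydroxy-2-methyl-2-(prop-2-en-1-yl)cyclohexan-1-one
Conditions: (S)-2-methyl-CBS-oxazaborolidine (20 mol %), catecholborane (1.0 equiv), toluene, −60 °C
Reagents that add atoms: none
Why: CBS reduction used as a desymmetrisation: the (S)-catalyst makes the carbinol R with the quaternary carbon as the large group, and of the two enantiotopic carbonyls the one that lets hydride enter anti to the allyl group is matched, so O9 ends cis to allyl and C8 is fixed; limiting the borane avoids the diol.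

Step 3
Reactants: 4 (2R,3R)-3-hydroxy-2-methyl-2-(prop-2-en-1-yl)cyclohexan-1-one
Product: 5 (2R,3R)-3-[(tert-butyldimethylsilyl)oxy]-2-methyl-2-(prop-2-en-1-yl)cyclohexan-1-one
Conditions: TBSOTf, 2,6-lutidine, CH2Cl2, −78 °C
Reagents that add atoms: tert-butyldimethylsilyl triflate, CC(C)(C)[Si](C)(C)OS(=O)(=O)C(F)(F)F
Why: Silyl triflate silylation of a hindered secondary alcohol; the hindered base leaves the ketone un-enolised at low temperature.

Step 4
Reactants: 5 (2R,3R)-3-[(tert-butyldimethylsilyl)oxy]-2-methyl-2-(prop-2-en-1-yl)cyclohexan-1-one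
Product: 6 (2R,3R)-3-[(tert-butyldimethylsilyl)oxy]-2,6-dimethyl-2-(prop-2-en-1-yl)cyclohexan-1-one (both C6 epimers)
Conditions: LDA, THF, −78 °C; MeI, −78 → −20 °C
Reagents that add atoms: iodomethane, CI
Why: Enolate alkylation; the ketone has only one enolisable α-carbon (future C12) because the other is quaternary, and the configuration of the new centre is irrelevant since it becomes sp2.

Step 5
Reactants: 6 (2R,3R)-3-[(tert-butyldimethylsilyl)oxy]-2,6-dimethyl-2-(prop-2-en-1-yl)cyclohexan-1-one
Product: 7 (5R,6R)-5-[(tert-butyldimethylsilyl)oxy]-2,6-dimethyl-6-(prop-2-en-1-yl)cyclohex-2-en-1-one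
Conditions: IBX, DMSO, 70 °C
Reagents that add atoms: none
Why: IBX α,β-dehydrogenation of a ketone through its enol; loss of the ring hydrogen at C11 gives the endocyclic, conjugated trisubstituted enone, and no palladium is present that could engage the allyl group.

Step 6
Reactants: 7 (5R,6R)-5-[(tert-butyldimethylsilyl)oxy]-2,6-dimethyl-6-(prop-2-en-1-yl)cyclohex-2-en-1-one
Product: 8 (5R,6R)-5-[(tert-butyldimethylsilyl)oxy]-2,6-dimethyl-6-[(1E)-prop-1-en-1-yl]cyclohex-2-en-1-one
Conditions: RuHCl(CO)(PPh3)3 (5 mol %), toluene, 80 °C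
Reagents that add atoms: none
Why: Ruthenium hydride addition and β-hydride elimination move the terminal double bond one position inward; it cannot migrate further because C8 is quaternary.

Step 7
Reactants: 8 (5R,6R)-5-[(tert-butyldimethylsilyl)oxy]-2,6-dimethyl-6-[(1E)-prop-1-en-1-yl]cyclohex-2-en-1-one
Product: 9 (1S,6R)-6-[(tert-butyldimethylsilyl)oxy]-1,3-dimethyl-2-oxocyclohex-3-ene-1-carbaldehyde
Conditions: O3, CH2Cl2, −78 °C (Sudan red 7B end point); PPh3, −78 °C → rt
Reagents that add atoms: ozone, [O-][O+]=O
Why: Ozonolysis; the electron-rich disubstituted olefin reacts far faster than the conjugated, electron-poor C11=C12, and the indicator stops the ozone feed; the non-enolisable keto aldehyde is used at once (the descriptor at C8 changes only because the priorities change).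

Step 8
Reactants: 9 (1S,6R)-6-[(tert-butyldimethylsilyl)oxy]-1,3-dimethyl-2-oxocyclohex-3-ene-1-carbaldehyde
Product: 10 (5R,6R)-5-[(tert-butyldimethylsilyl)oxy]-6-[(E)-2-iodoethenyl]-2,6-dimethylcyclohex-2-en-1-one
Conditions: CrCl2, CHI3, THF, 0 °C → rt
Reagents that add atoms: iodoform, IC(I)I
Why: Takai olefination; the geminal dichromium reagent adds to the aldehyde and not to the ketone, and anti elimination gives the E alkenyl iodide, favoured further by the bulky quaternary substituent; the new carbon is C6.

Step 9
Reactants: 10 (5R,6R)-5-[(tert-butyldimethylsilyl)oxy]-6-[(E)-2-iodoethenyl]-2,6-dimethylcyclohex-2-en-1-one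
Product: 11 (5R,6R)-5-[(tert-butyldimethylsilyl)oxy]-6-{(E)-2-[(4-methoxybenzyl)oxy]ethenyl}-2,6-dimethylcyclohex-2-en-1-one
Conditions: CuI (10 mol %), 3,4,7,8-tetramethyl-1,10-phenanthroline (20 mol %), Cs2CO3, 4-methoxybenzyl alcohol, toluene, 80 °C
Reagents that add atoms: 4-methoxybenzyl alcohol, COc1ccc(CO)cc1
Why: Copper-catalysed Ullmann-type C–O coupling of an alkenyl iodide with an alcohol proceeds with retention, so the E geometry set in step 8 is carried into the enol ether; C8 has no hydrogen, so the β,γ-olefin cannot move.

Step 10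
Reactants: 12 but-3-yn-1-ol; 13 4-methoxybenzyl chloride
Product: 14 1-[(but-3-yn-1-yloxy)methyl]-4-methoxybenzene
Conditions: NaH, Bu4NI (cat.), THF/DMF, 0 °C → rt
Reagents that add atoms: none
Why: Williamson ether synthesis with iodide catalysis; the alkoxide is far more nucleophilic than the acetylide is formed under these conditions.

Step 11
Reactants: 14 1-[(but-3-yn-1-yloxy)methyl]-4-methoxybenzene
Product: 16 1-({[(3E)-4-iodobut-3-en-1-yl]oxy}methyl)-4-methoxybenzene, via alkenylzirconocene chloride 15 (not isolated)
Conditions: Cp2Zr(H)Cl, THF, rt; I2, 0 °C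
Reagents that add atoms: iodine, II
Why: Hydrozirconation adds Zr–H syn with zirconium at the terminal carbon, and iodinolysis of the carbon–zirconium bond goes with retention, giving the E alkenyl iodide.

Step 12
Reactants: 16 1-({[(3E)-4-iodobut-3-en-1-yl]oxy}methyl)-4-methoxybenzene; 11 (5R,6R)-5-[(tert-butyldimethylsilyl)oxy]-6-{(E)-2-[(4-methoxybenzyl)oxy]ethenyl}-2,6-dimethylcyclohex-2-en-1-one
Product: 18 (1S,5R,6R)-5-[(tert-butyldimethylsilyl)oxy]-6-{(E)-2-[(4-methoxybenzyl)oxy]ethenyl}-1-{(1E)-4-[(4-methoxybenzyl)oxy]but-1-en-1-yl}-2,6-dimethylcyclohex-2-en-1-ol, via alkenyllithium 17 (not isolated)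
Conditions: t-BuLi (2.0 equiv), Et2O, −78 °C; then 11, THF, −78 → −40 °C
Reagents that add atoms: none
Why: Iodine–lithium exchange with retention gives the E alkenyllithium, which adds 1,2 to the enone carbonyl; the C8 alkenyl ether arm and the C9 silyloxy group lie on the same face of ring A, so attack comes from the C8-methyl face and the new arm ends trans to the C8 arm (C1 S), with O1 syn to O9.

Step 13
Reactants: 18 the cyclohexenol of step 12
Product: 19 (1R,2R,3S)-2-{(E)-2-[(4-methoxybenzyl)oxy]ethenyl}-3-{(1E)-4-[(4-methoxybenzyl)oxy]but-1-en-1-yl}-2,4-dimethylcyclohex-4-ene-1,3-diol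
Conditions: TBAF, THF, rt
Reagents that add atoms: none
Why: Fluoride cleavage of the silyl ether; the hydrated fluoride does not generate a free tertiary alkoxide, so no premature rearrangement occurs.

Step 14
Reactants: 19 the syn diol of step 13
Product: 20 (2S,3S)-3-hydroxy-2-{(E)-2-[(4-methoxybenzyl)oxy]ethenyl}-3-{(1E)-4-[(4-methoxybenzyl)oxy]but-1-en-1-yl}-2,4-dimethylcyclohex-4-en-1-one
Conditions: Dess–Martin periodinane, pyridine, CH2Cl2, 0 °C
Reagents that add atoms: none
Why: Dess–Martin oxidation of the secondary C9 alcohol; the tertiary C1 alcohol cannot be oxidised, and pyridine buffering protects the enol ether and keeps the β-hydroxy, β,γ-unsaturated ketone from retro-aldol cleavage or olefin migration; the product is used at once.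

Step 15
Reactants: 20 the hydroxy ketone of step 14
Product: 21 (1S,2R,3S)-2-{(E)-2-[(4-methoxybenzyl)oxy]ethenyl}-3-{(1E)-4-[(4-methoxybenzyl)oxy]but-1-en-1-yl}-2,4-dimethylcyclohex-4-ene-1,3-diol
Conditions: NaBH4, MeOH/THF, −40 °C
Reagents that add atoms: none
Why: Borohydride reduction of a β-hydroxy ketone: in the half-chair with both alkenyl arms equatorial the C8 methyl is axial on one face and the C1 hydroxyl axial on the other, so hydride enters C9 anti to the methyl and on the side of the hydroxyl (which can bind boron), giving the equatorial C9 alcohol cis to the methyl and anti to O1 (C9 S); any syn diol 19 formed is returned to step 14.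

Step 16
Reactants: 21 the anti diol of step 15
Product: 22 (1S,5S,6R)-6-{(E)-2-[(4-methoxybenzyl)oxy]ethenyl}-1-{(1E)-4-[(4-methoxybenzyl)oxy]but-1-en-1-yl}-2,6-dimethyl-5-[(triisopropylsilyl)oxy]cyclohex-2-en-1-ol
Conditions: TIPSOTf, 2,6-lutidine, CH2Cl2, −78 → 0 °C
Reagents that add atoms: triisopropylsilyl triflate, CC(C)[Si](C(C)C)(C(C)C)OS(=O)(=O)C(F)(F)F
Why: Silylation distinguishes the secondary C9 hydroxyl from the tertiary, doubly allylic C1 hydroxyl on steric grounds; the bulky triisopropylsilyl group is chosen because it does not migrate to the C1 alkoxide in the next step.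

Step 17
Reactants: 22 the trans-dialkenylcyclohexenol of step 16
Product: 25 (2Z,5S,6E,8S,9R)-8-[(4-methoxybenzyl)oxy]-9-{2-[(4-methoxybenzyl)oxy]ethyl}-2,6-dimethyl-5-[(triisopropylsilyl)oxy]cyclodeca-2,6-dien-1-one, via potassium alkoxide 23 (not isolated), via potassium enolate 24 (not isolated)
Conditions: KH, 18-crown-6, THF, 0 °C → rt; AcOH, −78 °C
Reagents that add atoms: none
Why: KH deprotonates the tertiary alcohol and 18-crown-6 frees alkoxide 23 from its cation, which weakens the C1–C8 bond so that the [3,3]-sigmatropic shift runs near room temperature: C1–C8 breaks, C3–C6 forms, C7=C8 appears, and the C1 enolate 24 is protonated at C2 to give 25. The closest known reaction type is the anionic oxy-Cope rearrangement of trans-1,2-dialkenylcyclohexanols and 1,6-dialkenylcyclohex-2-enols to cyclodec-5-enones, which also tolerates enol ether termini. The ten-membered ring is not closed end to end but arises by four-carbon ring expansion of ring A (its six atoms plus C2, C3, C6 and C7), so no dilution is needed. Because the two arms are trans, only one chair is possible: both arms equatorial on ring A, O1 and the C8 methyl axial and C9 equatorial in the six-centre array; the other chair would need both ring A bonds axial, and the boat eclipses the arms. C9 equatorial and methyl axial at C8 give E-C7=C8, and the E enol ether places the 4-methoxybenzyloxy group equatorial, so the configuration of C8 is transferred to C6 as the target requires; the E alkenyl arm sets C3 in the same way (C3 later becomes sp2). C9 is a spectator and the Z olefin C11=C12 stays locked in ring A until the bond breaks. The ring olefin cannot act as a Cope terminus because C11 cannot reach C6, and silyl transfer from O9 is blocked by the triisopropylsilyl group and by the anti arrangement of O1 and O9.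

Step 18
Reactants: 25 the cyclodecadienone of step 17
Product: 26 (1S,2Z,5S,6E,8S,9R)-8-[(4-methoxybenzyl)oxy]-9-{2-[(4-methoxybenzyl)oxy]ethyl}-2,6-dimethyl-5-[(triisopropylsilyl)oxy]cyclodeca-2,6-dien-1-ol
Conditions: (R)-2-methyl-CBS-oxazaborolidine, catecholborane, toluene, −78 °C
Reagents that add atoms: none
Why: CBS reduction of an α-methyl enone: with the C12 alkenyl carbon as the large and C2H2 as the small group, the (R)-catalyst gives the (S)-carbinol; catecholborane at −78 °C leaves the trisubstituted olefins alone.

Step 19
Reactants: 26 the (1S)-alcohol of step 18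
Product: 27 the C1 tert-butyldimethylsilyl ether of 26 (C1 S; C3 2-(PMB-oxy)ethyl; C6 OPMB; C9 OTIPS)
Conditions: TBSOTf, 2,6-lutidine, CH2Cl2, −78 °C
Reagents that add atoms: tert-butyldimethylsilyl triflate, CC(C)(C)[Si](C)(C)OS(=O)(=O)C(F)(F)F
Why: Silylation of the allylic alcohol protects it from the oxoammonium oxidation and the enolate chemistry that follow.

Step 20
Reactants: 27 the bis-PMB ether of step 19
Product: 28 the 1,4-diol with free C5 (primary) and C6 (allylic) hydroxyls (C1 OTBS; C9 OTIPS)
Conditions: DDQ, CH2Cl2/pH 7 buffer, 0 °C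
Reagents that add atoms: none
Why: Oxidative cleavage of both 4-methoxybenzyl ethers (hydride abstraction, hydrolysis of the oxocarbenium ions); silyl ethers and olefins survive the buffered conditions.

Step 21
Reactants: 28 the 1,4-diol of step 20
Product: 30 the trans-fused γ-lactone (C5 carbonyl bonded to O6; H-3 and H-6 anti; C1 OTBS; C9 OTIPS), via lactol 29 (not isolated)
Conditions: TEMPO (20 mol %), PhI(OAc)2, CH2Cl2, rt
Reagents that add atoms: none
Why: Oxoammonium oxidation selects the primary alcohol; the aldehyde is trapped by the C6 hydroxyl as a five-membered lactol, which is oxidised on to the lactone, so C6 keeps its configuration and its allylic alcohol never reaches the ketone.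

Step 22
Reactants: 30 the γ-lactone of step 21
Product: 31 the α-(hydroxymethyl) lactone (CH2OH at C4 trans to C2)
Conditions: LDA, THF, −78 °C; CH2O (monomeric, from cracked paraformaldehyde), −78 → −40 °C
Reagents that add atoms: formaldehyde, C=O
Why: Aldol addition of the lithium lactone enolate to formaldehyde; the electrophile enters anti to C2, but the configuration at C4 is of no consequence because C4 becomes sp2.

Step 23
Reactants: 31 the α-(hydroxymethyl) lactone of step 22
Product: 34 the butenolide with C3=C4 and C4 CH2OH (C1 OTBS; C9 OTIPS), via α-phenylselenide 32 (not isolated), via selenoxide 33 (not isolated)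
Conditions: LDA (2.2 equiv), THF, −78 °C; PhSeBr; then H2O2, pyridine, CH2Cl2, 0 °C → rt
Reagents that add atoms: none
Why: Selenoxide syn-elimination: the dianion (alkoxide plus enolate, so no β-elimination of oxygen) is selenenylated anti to C2, which puts selenium cis to H-3; the selenoxide eliminates through that hydrogen and away from the carbinol carbon, as β-hydroxy selenoxides do, giving the endocyclic butenolide; pyridine suppresses epoxidation by perseleninic acid.

Step 24
Reactants: 34 the butenolide of step 23
Product: 35 the triol (C1 OH, C9 OH, CH2OH)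
Conditions: TBAF, AcOH, THF, rt
Reagents that add atoms: none
Why: Acetic acid-buffered fluoride removes both secondary silyl ethers without deprotonating the γ-position (C6) of the butenolide and without the strong acid that the 1,5-diene cannot tolerate.

Step 25
Reactants: 35 the triol of step 24
Product: 37 the C1,C9-diacetate with CH2OTBS, via primary silyl ether diol 36 (not isolated)
Conditions: TBSCl, imidazole, CH2Cl2, −20 °C; then Ac2O, pyridine, DMAP, 0 °C → rt
Reagents that add atoms: tert-butyldimethylsilyl chloride, CC(C)(C)[Si](C)(C)Cl; acetic anhydride, CC(=O)OC(C)=O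
Why: The unhindered primary allylic hydroxyl is silylated selectively at low temperature; the two secondary hydroxyls are then acetylated in the same flask under nucleophilic catalysis, with retention at C1 and C9.

Step 26
Reactants: 37 the diacetate of step 25
Product: 38 the target, (1S,6R,9S)-diacetate with free CH2OH
Conditions: HF·pyridine, pyridine, THF, 0 °C
Reagents that add atoms: none
Why: Buffered HF·pyridine cleaves the primary silyl ether; the acetates, the butenolide and the 1,5-diene are untouched under these mild conditions.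

**Compound list**

1 | 2-methylcyclohexane-1,3-dione | CC1C(=O)CCCC1=O | starting material
2 | allyl bromide | C=CCBr | starting material
3 | 2-methyl-2-(prop-2-en-1-yl)cyclohexane-1,3-dione | CC1(CC=C)C(=O)CCCC1=O | intermediate
4 | (2R,3R)-3-hydroxy-2-methyl-2-(prop-2-en-1-yl)cyclohexan-1-one (OH cis to allyl) | O=C1CCC[C@@H](O)[C@@]1(C)CC=C | intermediate
5 | (2R,3R)-3-[(tert-butyldimethylsilyl)oxy]-2-methyl-2-(prop-2-en-1-yl)cyclohexan-1-one | O=C1CCC[C@@H](O[Si](C)(C)C(C)(C)C)[C@@]1(C)CC=C | intermediate
6 | (2R,3R)-3-[(tert-butyldimethylsilyl)oxy]-2,6-dimethyl-2-(prop-2-en-1-yl)cyclohexan-1-one (C6 epimers) | O=C1C(C)CC[C@@H](O[Si](C)(C)C(C)(C)C)[C@@]1(C)CC=C | intermediate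
7 | (5R,6R)-5-[(tert-butyldimethylsilyl)oxy]-2,6-dimethyl-6-(prop-2-en-1-yl)cyclohex-2-en-1-one | O=C1C(C)=CC[C@@H](O[Si](C)(C)C(C)(C)C)[C@@]1(C)CC=C | intermediate
8 | (5R,6R)-5-[(tert-butyldimethylsilyl)oxy]-2,6-dimethyl-6-[(1E)-prop-1-en-1-yl]cyclohex-2-en-1-one | O=C1C(C)=CC[C@@H](O[Si](C)(C)C(C)(C)C)[C@@]1(C)/C=C/C | intermediate
9 | (1S,6R)-6-[(tert-butyldimethylsilyl)oxy]-1,3-dimethyl-2-oxocyclohex-3-ene-1-carbaldehyde | O=C1C(C)=CC[C@@H](O[Si](C)(C)C(C)(C)C)[C@@]1(C)C=O | intermediate
10 | (5R,6R)-5-[(tert-butyldimethylsilyl)oxy]-6-[(E)-2-iodoethenyl]-2,6-dimethylcyclohex-2-en-1-one | O=C1C(C)=CC[C@@H](O[Si](C)(C)C(C)(C)C)[C@@]1(C)/C=C/I | intermediate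
11 | (5R,6R)-5-[(tert-butyldimethylsilyl)oxy]-6-{(E)-2-[(4-methoxybenzyl)oxy]ethenyl}-2,6-dimethylcyclohex-2-en-1-one | O=C1C(C)=CC[C@@H](O[Si](C)(C)C(C)(C)C)[C@@]1(C)/C=C/OCc1ccc(OC)cc1 | intermediate
12 | but-3-yn-1-ol | C#CCCO | starting material
13 | 4-methoxybenzyl chloride | COc1ccc(CCl)cc1 | starting material
14 | 1-[(but-3-yn-1-yloxy)methyl]-4-methoxybenzene | C#CCCOCc1ccc(OC)cc1 | intermediate
15 | (E)-alkenylzirconocene chloride from 14 | Cl[Zr](/C=C/CCOCc1ccc(OC)cc1)(C1C=CC=C1)C1C=CC=C1 | intermediate (not isolated)
16 | 1-({[(3E)-4-iodobut-3-en-1-yl]oxy}methyl)-4-methoxybenzene | I/C=C/CCOCc1ccc(OC)cc1 | intermediate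
17 | (E)-4-[(4-methoxybenzyl)oxy]but-1-en-1-yllithium | [Li]/C=C/CCOCc1ccc(OC)cc1 | intermediate (not isolated)
18 | (1S,5R,6R)-5-[(tert-butyldimethylsilyl)oxy]-6-{(E)-2-[(4-methoxybenzyl)oxy]ethenyl}-1-{(1E)-4-[(4-methoxybenzyl)oxy]but-1-en-1-yl}-2,6-dimethylcyclohex-2-en-1-ol (arms trans, O1 syn to O9) | O[C@@]1(/C=C/CCOCc2ccc(OC)cc2)C(C)=CC[C@@H](O[Si](C)(C)C(C)(C)C)[C@@]1(C)/C=C/OCc1ccc(OC)cc1 | intermediate
19 | (1R,2R,3S)-2-{(E)-2-[(4-methoxybenzyl)oxy]ethenyl}-3-{(1E)-4-[(4-methoxybenzyl)oxy]but-1-en-1-yl}-2,4-dimethylcyclohex-4-ene-1,3-diol (syn diol) | O[C@@]1(/C=C/CCOCc2ccc(OC)cc2)C(C)=CC[C@@H](O)[C@@]1(C)/C=C/OCc1ccc(OC)cc1 | intermediate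
20 | (2S,3S)-3-hydroxy-2-{(E)-2-[(4-methoxybenzyl)oxy]ethenyl}-3-{(1E)-4-[(4-methoxybenzyl)oxy]but-1-en-1-yl}-2,4-dimethylcyclohex-4-en-1-one | O[C@@]1(/C=C/CCOCc2ccc(OC)cc2)C(C)=CCC(=O)[C@@]1(C)/C=C/OCc1ccc(OC)cc1 | intermediate
21 | (1S,2R,3S)-2-{(E)-2-[(4-methoxybenzyl)oxy]ethenyl}-3-{(1E)-4-[(4-methoxybenzyl)oxy]but-1-en-1-yl}-2,4-dimethylcyclohex-4-ene-1,3-diol (anti diol) | O[C@@]1(/C=C/CCOCc2ccc(OC)cc2)C(C)=CC[C@H](O)[C@@]1(C)/C=C/OCc1ccc(OC)cc1 | intermediate
22 | (1S,5S,6R)-6-{(E)-2-[(4-methoxybenzyl)oxy]ethenyl}-1-{(1E)-4-[(4-methoxybenzyl)oxy]but-1-en-1-yl}-2,6-dimethyl-5-[(triisopropylsilyl)oxy]cyclohex-2-en-1-ol | O[C@@]1(/C=C/CCOCc2ccc(OC)cc2)C(C)=CC[C@H](O[Si](C(C)C)(C(C)C)C(C)C)[C@@]1(C)/C=C/OCc1ccc(OC)cc1 | intermediate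
23 | potassium alkoxide of 22 | [K+].[O-][C@@]1(/C=C/CCOCc2ccc(OC)cc2)C(C)=CC[C@H](O[Si](C(C)C)(C(C)C)C(C)C)[C@@]1(C)/C=C/OCc1ccc(OC)cc1 | intermediate (not isolated)
24 | potassium C1 enolate of 25 (C1=C2 with C12 trans to C3) | [C@H]1(CCOCc2ccc(OC)cc2)[C@H](OCc2ccc(OC)cc2)/C=C(\C)[C@@H](O[Si](C(C)C)(C(C)C)C(C)C)C/C=C(C)\C([O-])=C\1.[K+] | intermediate (not isolated)
25 | (2Z,5S,6E,8S,9R)-8-[(4-methoxybenzyl)oxy]-9-{2-[(4-methoxybenzyl)oxy]ethyl}-2,6-dimethyl-5-[(triisopropylsilyl)oxy]cyclodeca-2,6-dien-1-one | O=C1C[C@@H](CCOCc2ccc(OC)cc2)[C@H](OCc2ccc(OC)cc2)/C=C(\C)[C@@H](O[Si](C(C)C)(C(C)C)C(C)C)C/C=C\1C | intermediate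
26 | (1S,2Z,5S,6E,8S,9R)-8-[(4-methoxybenzyl)oxy]-9-{2-[(4-methoxybenzyl)oxy]ethyl}-2,6-dimethyl-5-[(triisopropylsilyl)oxy]cyclodeca-2,6-dien-1-ol | O[C@H]1C[C@@H](CCOCc2ccc(OC)cc2)[C@H](OCc2ccc(OC)cc2)/C=C(\C)[C@@H](O[Si](C(C)C)(C(C)C)C(C)C)C/C=C\1C | intermediate
27 | C1 tert-butyldimethylsilyl ether of 26 | CC(C)(C)[Si](C)(C)O[C@H]1C[C@@H](CCOCc2ccc(OC)cc2)[C@H](OCc2ccc(OC)cc2)/C=C(\C)[C@@H](O[Si](C(C)C)(C(C)C)C(C)C)C/C=C\1C | intermediate
28 | 1,4-diol: C3 2-hydroxyethyl, C6 OH, C1 OTBS, C9 OTIPS | CC(C)(C)[Si](C)(C)O[C@H]1C[C@@H](CCO)[C@H](O)/C=C(\C)[C@@H](O[Si](C(C)C)(C(C)C)C(C)C)C/C=C\1C | intermediate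
29 | lactol (C5 hemiacetal closed onto O6) | CC(C)(C)[Si](C)(C)O[C@H]1C[C@H]2CC(O)O[C@@H]2/C=C(\C)[C@@H](O[Si](C(C)C)(C(C)C)C(C)C)C/C=C\1C | intermediate (not isolated)
30 | trans-fused γ-lactone (C5=O, O6; H-3 and H-6 anti; C1 OTBS; C9 OTIPS) | CC(C)(C)[Si](C)(C)O[C@H]1C[C@H]2CC(=O)O[C@@H]2/C=C(\C)[C@@H](O[Si](C(C)C)(C(C)C)C(C)C)C/C=C\1C | intermediate
31 | α-(hydroxymethyl) lactone (CH2OH at C4 trans to C2) | CC(C)(C)[Si](C)(C)O[C@H]1C[C@H]2[C@H](CO)C(=O)O[C@@H]2/C=C(\C)[C@@H](O[Si](C(C)C)(C(C)C)C(C)C)C/C=C\1C | intermediate
32 | α-phenylselenide of 31 (PhSe at C4 cis to H-3) | CC(C)(C)[Si](C)(C)O[C@H]1C[C@H]2[C@](CO)([Se]c3ccccc3)C(=O)O[C@@H]2/C=C(\C)[C@@H](O[Si](C(C)C)(C(C)C)C(C)C)C/C=C\1C | intermediate (not isolated)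
33 | selenoxide of 32 | CC(C)(C)[Si](C)(C)O[C@H]1C[C@H]2[C@](CO)([Se](=O)c3ccccc3)C(=O)O[C@@H]2/C=C(\C)[C@@H](O[Si](C(C)C)(C(C)C)C(C)C)C/C=C\1C | intermediate (not isolated)
34 | butenolide: C3=C4, C4 CH2OH, C1 OTBS, C9 OTIPS | CC(C)(C)[Si](C)(C)O[C@H]1CC2=C(CO)C(=O)O[C@@H]2/C=C(\C)[C@@H](O[Si](C(C)C)(C(C)C)C(C)C)C/C=C\1C | intermediate
35 | triol (C1 OH, C9 OH, CH2OH) | O[C@H]1CC2=C(CO)C(=O)O[C@@H]2/C=C(\C)[C@@H](O)C/C=C\1C | intermediate
36 | primary tert-butyldimethylsilyl ether of 35 (C1 and C9 hydroxyls free) | O[C@H]1CC2=C(CO[Si](C)(C)C(C)(C)C)C(=O)O[C@@H]2/C=C(\C)[C@@H](O)C/C=C\1C | intermediate (not isolated)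
37 | C1,C9-diacetate with CH2OTBS | CC(=O)O[C@H]1CC2=C(CO[Si](C)(C)C(C)(C)C)C(=O)O[C@@H]2/C=C(\C)[C@@H](OC(C)=O)C/C=C\1C | intermediate
38 | target: (1S,6R,9S)-C1,C9-diacetate of the α-(hydroxymethyl)butenolide-fused (7E,11Z)-cyclodecadiene | CC(=O)O[C@H]1CC2=C(CO)C(=O)O[C@@H]2/C=C(\C)[C@@H](OC(C)=O)C/C=C\1C | target

**Step count.** Total: 26 steps. Longest linear sequence: 24 steps (steps 1–9 and 12–26); steps 10–11 make the side arm.

**Least certain steps**

Step 17 (key step). The alkoxide may cleave at C1–C8 without the C3–C6 bond forming, or part of the material may pass through a boat and erode the C6 configuration. The fallback leaves the anionic regime. Alcohol 22 is heated without base (o-dichlorobenzene, about 200 °C, base-washed sealed vessel, a trace of iPr2NEt as acid scavenger). The neutral oxy-Cope shift passes through the same chair and gives the C1 enol F1, which tautomerises to 25. The fallback sets out from 22 and returns at 25.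

Step 9. Carbon–oxygen bond formation at copper may be slow on this substrate, leaving time for base-mediated γ-deprotonation of the enone or reductive loss of iodine. The fallback starts from aldehyde 9. Boryl-olefination of the Takai type (CrCl2, LiI, Cl2CHB(pin)) gives the (E)-alkenyl pinacol boronate F2. Oxidative coupling with 4-methoxybenzyl alcohol (Cu(OAc)2, Et3N, rt, air) then forms the enol ether with retention at room temperature. The fallback returns at 11.

Step 12. The basic alkenyllithium may deprotonate C10 of the hindered enone instead of adding, or facial selectivity may erode. The fallback sets out from 11 and alkyne 14. The lithium acetylide of 14 (n-BuLi, THF, −78 °C), which is slimmer and less basic, adds to C1 from the same face to give the propargylic alcohol F3. Hydroxyl-directed trans-hydroalumination with NaAlH2(OCH2CH2OMe)2 then gives the E allylic alcohol. The fallback returns at 18.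

Step 15. Hydride may attack from the C8-methyl face and regenerate the syn diol, and the basic medium may open 20 by retro-aldol cleavage or move C11=C12 into conjugation with C9. The fallback replaces external attack by internal delivery. Me4NBH(OAc)3 in MeCN/AcOH at −30 °C (Evans–Saksena reduction) binds to O1 and transfers hydride within the molecule to the same face of C9, under non-basic conditions. It sets out from 20 and returns at 21; no new compound is formed (F0).

Step 18. The conformation of the ten-membered ring, not the catalyst, may decide which face of the C1 carbonyl is open, giving the wrong epimer. The fallback accepts substrate control. Luche reduction of 25 (NaBH4, CeCl3·7H2O, MeOH, −78 °C) gives whichever alcohol the ring prefers. If this is the (1R)-alcohol F4, Mitsunobu inversion with 4-nitrobenzoic acid (PPh3, DIAD) gives the (1S)-4-nitrobenzoate F5, and methanolysis (K2CO3, MeOH) gives the (1S)-alcohol. The fallback sets out from 25 and returns at 26.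

Step 23. The dianion may lose formaldehyde by retro-aldol reaction, selenium may enter on the face away from H-3 so that no endocyclic syn-elimination is possible, or the ring olefins may be epoxidised. The fallback separates desaturation from hydroxymethylation and starts from lactone 30. Selenenylation of its enolate gives the α-phenylselenide F6, which can equilibrate at C4. Its selenoxide F7 eliminates to the α-unsubstituted butenolide F8. Iodination (I2, pyridine) gives the α-iodobutenolide F9, and Stille coupling with (tributylstannyl)methanol (Pd(PPh3)4, dioxane, 80 °C) installs the CH2OH group. The fallback returns at 34.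

## Further compounds

F1 | step 17 | C1 enol of 25 (C1=C2 with C12 trans to C3) | [C@H]1(CCOCc2ccc(OC)cc2)[C@H](OCc2ccc(OC)cc2)/C=C(\C)[C@@H](O[Si](C(C)C)(C(C)C)C(C)C)C/C=C(C)\C(O)=C\1
F2 | step 9 | (5R,6R)-5-[(tert-butyldimethylsilyl)oxy]-2,6-dimethyl-6-[(E)-2-(4,4,5,5-tetramethyl-1,3,2-dioxaborolan-2-yl)ethenyl]cyclohex-2-en-1-one | O=C1C(C)=CC[C@@H](O[Si](C)(C)C(C)(C)C)[C@@]1(C)/C=C/B1OC(C)(C)C(C)(C)O1
F3 | step 12 | propargylic alcohol: 18 with a C2≡C3 triple bond | O[C@@]1(C#CCCOCc2ccc(OC)cc2)C(C)=CC[C@@H](O[Si](C)(C)C(C)(C)C)[C@@]1(C)/C=C/OCc1ccc(OC)cc1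
F0 | step 15 | none | none
F4 | step 18 | (1R)-alcohol, C1 epimer of 26 | O[C@@H]1C[C@@H](CCOCc2ccc(OC)cc2)[C@H](OCc2ccc(OC)cc2)/C=C(\C)[C@@H](O[Si](C(C)C)(C(C)C)C(C)C)C/C=C\1C
F5 | step 18 | (1S)-4-nitrobenzoate of 26 | O=C(O[C@H]1C[C@@H](CCOCc2ccc(OC)cc2)[C@H](OCc2ccc(OC)cc2)/C=C(\C)[C@@H](O[Si](C(C)C)(C(C)C)C(C)C)C/C=C\1C)c1ccc(cc1)[N+](=O)[O-]
F6 | step 23 | α-phenylselenide of lactone 30 (C4 epimers) | CC(C)(C)[Si](C)(C)O[C@H]1C[C@H]2C([Se]c3ccccc3)C(=O)O[C@@H]2/C=C(\C)[C@@H](O[Si](C(C)C)(C(C)C)C(C)C)C/C=C\1C
F7 | step 23 | selenoxide of F6 | CC(C)(C)[Si](C)(C)O[C@H]1C[C@H]2C([Se](=O)c3ccccc3)C(=O)O[C@@H]2/C=C(\C)[C@@H](O[Si](C(C)C)(C(C)C)C(C)C)C/C=C\1C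
F8 | step 23 | α-unsubstituted butenolide (C3=C4, C4 H; C1 OTBS; C9 OTIPS) | CC(C)(C)[Si](C)(C)O[C@H]1CC2=CC(=O)O[C@@H]2/C=C(\C)[C@@H](O[Si](C(C)C)(C(C)C)C(C)C)C/C=C\1C
F9 | step 23 | α-iodobutenolide (C4 iodide) | CC(C)(C)[Si](C)(C)O[C@H]1CC2=C(I)C(=O)O[C@@H]2/C=C(\C)[C@@H](O[Si](C(C)C)(C(C)C)C(C)C)C/C=C\1C
A1 | alternative 1 | open-chain ynal (C9 aldehyde, C7≡C8–CH3, C1 and C6 OTBS, C3=C4 enoate) | O=CC/C=C(C)\[C@@H](O[Si](C)(C)C(C)(C)C)C/C(=C(\COCc1ccc(OC)cc1)C(=O)OC)[C@H](O[Si](C)(C)C(C)(C)C)C#CC
A2 | alternative 1 | ten-membered E,Z-diene with C9 OSiEt3 and the seco-butenolide enoate | CC(C)(C)[Si](C)(C)O[C@H]1C/C(=C(\COCc2ccc(OC)cc2)C(=O)OC)[C@H](O[Si](C)(C)C(C)(C)C)/C=C(\C)[C@@H](O[Si](CC)(CC)CC)C/C=C\1C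
A3 | alternative 2 | trans-fused decalin: C1 OH, C8 CH3, equatorial C7 mesylate, C6 OPMB, C3 dioxolane, C9 OTBS, C11=C12 | O[C@@]12C(C)=CC[C@H](O[Si](C)(C)C(C)(C)C)[C@@]1(C)[C@H](OS(C)(=O)=O)[C@@H](OCc3ccc(OC)cc3)C4(OCCO4)C2
A4 | alternative 2 | (2Z,6E)-cyclodecadienone with C3 dioxolane, C6 OPMB and C9 OTBS | O=C1CC2(OCCO2)[C@H](OCc3ccc(OC)cc3)/C=C(\C)[C@@H](O[Si](C)(C)C(C)(C)C)C/C=C\1C
A5 | alternative 3 | open-chain Z alkenyl iodide (C12) and allylic stannane (C2) with intact butenolide | I/C(C)=C\C[C@H](O[Si](C)(C)C(C)(C)C)/C(C)=C/[C@H]1OC(=O)C(COCc2ccc(OC)cc2)=C1C[Sn](CCCC)(CCCC)CCCC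
A6 | alternative 3 | macrocyclic C1 ketone with intact butenolide (C9 OTBS, CH2OPMB) | O=C1CC2=C(COCc3ccc(OC)cc3)C(=O)O[C@@H]2/C=C(\C)[C@@H](O[Si](C)(C)C(C)(C)C)C/C=C\1C
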